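## Retrosynthetic overview

1. The target comes from its silyl ether 21, which is formed by a one-flask double ring-closing metathesis of the acyclic hexaene ester 20. The pyran ring (chromene C3=C4) and the butenolide (C3=C4) close together; the benzene ring is bought.
2. Ester 20 comes from an enantioselective SN2′ esterification of the (Z)-allylic trichloroacetimidate 15 with the acrylic acid 19, which sets the lactone stereocentre.
3. Imidate 15 comes from the prenyl terminus of a linalyl aryl ether: SeO2 oxidation of the (E)-methyl, bromide, copper–alkyne coupling with propargyl alcohol, Z-semihydrogenation.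
4. The linalyl aryl ether comes from (R)-linalool and 5-bromo-2-fluoro-3-methylbenzaldehyde by SNAr then Wittig; the quaternary centre is taken from the chiral pool with retention, and Br is later turned into the protected phenol.
5. Acid 19 comes from 6-methylhept-5-en-2-one by kinetic enol triflate formation and hydroxycarbonylation. Ring order: arene (bought), then pyran and butenolide together in the last step.

Assumption: (R)-(−)-linalool (≥97% ee) and 5-bromo-2-fluoro-3-methylbenzaldehyde are taken as catalogue chemicals.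

## Route

Step 1
Reactants: 1 (R)-(−)-linalool; 2 5-bromo-2-fluoro-3-methylbenzaldehyde
Product: 5 5-bromo-2-{[(3R)-3,7-dimethylocta-1,6-dien-3-yl]oxy}-1-ethenyl-3-methylbenzene, via potassium linaloolate 3 (not isolated), via aldehyde ether 4 (not isolated)
Conditions: KH, THF, 0 °C; 2, DMF, 0 °C → rt; then Ph3P=CH2 (from Ph3PCH3Br, KOtBu), THF, 0 °C → rt
Reagents that add atoms: methyltriphenylphosphonium bromide C[P+](c1ccccc1)(c1ccccc1)c1ccccc1.[Br-]
Why: SNAr of the tertiary alkoxide on the ortho-formyl-activated aryl fluoride leaves the C–O bond of linalool untouched (C3 stays R), and Wittig methylenation in the same flask removes the electron-poor, ionisation-prone aldehyde ether before isolation.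

Step 2
Reactants: 5 5-bromo-2-{[(3R)-3,7-dimethylocta-1,6-dien-3-yl]oxy}-1-ethenyl-3-methylbenzene
Product: 8 4-{[(3R)-3,7-dimethylocta-1,6-dien-3-yl]oxy}-3-ethenyl-5-methylphenol, via aryllithium 6 (not isolated), via lithium aryltrimethoxyborate 7 (not isolated)
Conditions: n-BuLi, THF, −78 °C; B(OMe)3, −78 → 0 °C; then 30% H2O2, aq NaOH, 0 °C
Reagents that add atoms: hydrogen peroxide OO
Why: Bromine–lithium exchange at −78 °C outruns addition to the styrene, and borylation–oxidation of the aryllithium gives the phenol (lithiation–borylation–oxidation); the quaternary ether carbon has no α-hydrogen to lose.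

Step 3
Reactants: 8 4-{[(3R)-3,7-dimethylocta-1,6-dien-3-yl]oxy}-3-ethenyl-5-methylphenol
Product: 9 {4-[(3R)-3,7-dimethylocta-1,6-dien-3-yl]oxy-3-ethenyl-5-methylphenoxy}tri(propan-2-yl)silane
Conditions: iPr3SiCl, imidazole, DMF, rt
Reagents that add atoms: chlorotri(propan-2-yl)silane CC(C)[Si](Cl)(C(C)C)C(C)C
Why: Silylation of the unhindered phenol gives a bulky silyl ether that shields the oxidation-prone 4-alkoxyphenol through the oxidative and basic steps that follow.

Step 4
Reactants: 9 {4-[(3R)-3,7-dimethylocta-1,6-dien-3-yl]oxy-3-ethenyl-5-methylphenoxy}tri(propan-2-yl)silane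
Product: 10 (2E,6R)-6-{2-ethenyl-6-methyl-4-[tri(propan-2-yl)silyloxy]phenoxy}-2,6-dimethylocta-2,7-dien-1-ol
Conditions: SeO2 (0.5 equiv), t-BuOOH, CH2Cl2, 0 °C → rt, stopped at partial conversion
Reagents that add atoms: tert-butyl hydroperoxide CC(C)(C)OO (terminal oxidant; the oxygen is passed on through selenium dioxide O=[Se]=O)
Why: SeO2/t-BuOOH allylic oxidation (ene reaction then [2,3]-sigmatropic shift) hydroxylates the (E)-methyl of the gem-dimethyl alkene with retention of the E geometry; the two vinyl groups carry no allylic hydrogen.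

Step 5
Reactants: 10 (2E,6R)-6-{2-ethenyl-6-methyl-4-[tri(propan-2-yl)silyloxy]phenoxy}-2,6-dimethylocta-2,7-dien-1-ol
Product: 11 [4-{[(3R,6E)-8-bromo-3,7-dimethylocta-1,6-dien-3-yl]oxy}-3-ethenyl-5-methylphenoxy]tri(propan-2-yl)silane
Conditions: CBr4, PPh3, CH2Cl2, −20 → 0 °C
Reagents that add atoms: tetrabromomethane BrC(Br)(Br)Br
Why: Appel bromination of the primary allylic alcohol under neutral conditions gives the allylic bromide without allylic shift or loss of the tertiary aryl ether.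

Step 6
Reactants: 11 [4-{[(3R,6E)-8-bromo-3,7-dimethylocta-1,6-dien-3-yl]oxy}-3-ethenyl-5-methylphenoxy]tri(propan-2-yl)silane; 12 prop-2-yn-1-ol
Product: 13 (5E,9R)-9-{2-ethenyl-6-methyl-4-[tri(propan-2-yl)silyloxy]phenoxy}-5,9-dimethylundeca-5,10-dien-2-yn-1-ol
Conditions: CuI (10 mol%), K2CO3, n-Bu4NCl (cat.), DMF, rt
Reagents that add atoms: none
Why: Copper-catalysed SN2 coupling of a terminal alkyne with a primary allylic bromide gives the skipped enyne at the unhindered CH2 terminus with the E-alkene intact.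

Step 7
Reactants: 13 (5E,9R)-9-{2-ethenyl-6-methyl-4-[tri(propan-2-yl)silyloxy]phenoxy}-5,9-dimethylundeca-5,10-dien-2-yn-1-ol
Product: 14 (2Z,5E,9R)-9-{2-ethenyl-6-methyl-4-[tri(propan-2-yl)silyloxy]phenoxy}-5,9-dimethylundeca-2,5,10-trien-1-ol
Conditions: H2 (1 atm, 1.0 equiv uptake), Pd/CaCO3 poisoned with Pb(OAc)2, quinoline, EtOAc, rt
Reagents that add atoms: none
Why: Syn semihydrogenation on poisoned palladium gives the (Z)-allylic alcohol; the alkyne binds far more strongly than the terminal alkenes, so the reaction is stopped after one equivalent of hydrogen.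

Step 8
Reactants: 14 (2Z,5E,9R)-9-{2-ethenyl-6-methyl-4-[tri(propan-2-yl)silyloxy]phenoxy}-5,9-dimethylundeca-2,5,10-trien-1-ol
Product: 15 (2Z,5E,9R)-9-{2-ethenyl-6-methyl-4-[tri(propan-2-yl)silyloxy]phenoxy}-5,9-dimethylundeca-2,5,10-trien-1-yl 2,2,2-trichloroethanimidate
Conditions: Cl3CCN, DBU (10 mol%), CH2Cl2, 0 °C
Reagents that add atoms: trichloroacetonitrile N#CC(Cl)(Cl)Cl
Why: Base-catalysed addition of the primary alcohol to the nitrile gives the trichloroacetimidate, which serves as leaving group and palladium-binding handle in step 11.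

Step 9
Reactants: 16 6-methylhept-5-en-2-one
Product: 18 6-methylhepta-1,5-dien-2-yl trifluoromethanesulfonate, via lithium enolate 17 (not isolated)
Conditions: LiN(iPr)2, THF, −78 °C; PhNTf2, −78 °C → rt
Reagents that add atoms: N-phenylbis(trifluoromethanesulfonimide) O=S(=O)(N(c1ccccc1)S(=O)(=O)C(F)(F)F)C(F)(F)F
Why: Kinetic deprotonation of the methyl ketone at the methyl group and O-triflation give the terminal enol triflate.

Step 10
Reactants: 18 6-methylhepta-1,5-dien-2-yl trifluoromethanesulfonate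
Product: 19 6-methyl-2-methylidenehept-5-enoic acid
Conditions: Pd(OAc)2 (5 mol%), dppf, CO (1 atm), Et3N, H2O, DMF, 60 °C; acidic work-up
Reagents that add atoms: carbon monoxide [C-]#[O+]; water O
Why: Palladium-catalysed hydroxycarbonylation of the vinyl triflate (oxidative addition, CO insertion, hydrolysis of the acylpalladium) gives the 2-substituted acrylic acid directly.

Step 11
Reactants: 15 (2Z,5E,9R)-9-{2-ethenyl-6-methyl-4-[tri(propan-2-yl)silyloxy]phenoxy}-5,9-dimethylundeca-2,5,10-trien-1-yl 2,2,2-trichloroethanimidate; 19 6-methyl-2-methylidenehept-5-enoic acid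
Product: 20 (3R,5E,9R)-9-{2-ethenyl-6-methyl-4-[tri(propan-2-yl)silyloxy]phenoxy}-5,9-dimethylundeca-1,5,10-trien-3-yl 6-methyl-2-methylidenehept-5-enoate
Conditions: [(Rp,S)-COP-OAc]2 (1 mol%; the acetate-bridged dimer [Pd(μ-OAc){(η5-2-[(4S)-4-isopropyloxazolin-2-yl]cyclopentadienyl-C,N)Co(η4-C4Ph4)}]2), 19 (3 equiv), CH2Cl2, rt
Reagents that add atoms: none
Why: Enantioselective SN2′ allylic esterification by the chiral divalent-palladium palladacycle — imidate-bound Pd activates the Z-alkene, the carboxylate adds anti at C3 and trichloroacetamide leaves — sets the lactone carbinol centre, the (Rp,S) catalyst being the antipode I recall as giving 3R esters from (Z)-imidates (to be confirmed on the first run; the (Sp,R) antipode is equally available).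

Step 12
Reactants: 20 (3R,5E,9R)-9-{2-ethenyl-6-methyl-4-[tri(propan-2-yl)silyloxy]phenoxy}-5,9-dimethylundeca-1,5,10-trien-3-yl 6-methyl-2-methylidenehept-5-enoate
Product: 22 2'-epi-tuberatolide B, via silyl-protected 2'-epi-tuberatolide B 21 (not isolated)
Conditions: second-generation Hoveyda–Grubbs catalyst RuCl2(H2IMes)(=CH-C6H4-2-OiPr) (10 mol%), toluene (2 mM), 45 → 80 °C, argon sparge; then Bu4NF/AcOH (1:1), THF, 0 °C
Reagents that add atoms: none
Why: Double ring-closing metathesis — the carbene loads on the unhindered styrene and closes the pyran on the neighbouring vinyl, and loads on the carbinol vinyl and closes the butenolide on the 1,1-disubstituted acrylate — while the only other feasible closure (linalyl vinyl onto the trisubstituted chain alkene, a cyclopentene) needs the carbene on the hindered vinyl that the styrene pre-empts; both stereocentres are spectators, and acetic-acid-buffered fluoride then frees the phenol without epimerising the lactone.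

## Compound list

1 | (R)-(−)-linalool, (3R)-3,7-dimethylocta-1,6-dien-3-ol | C=C[C@](C)(O)CCC=C(C)C | starting material
2 | 5-bromo-2-fluoro-3-methylbenzaldehyde | O=Cc1cc(Br)cc(C)c1F | starting material
3 | potassium (3R)-3,7-dimethylocta-1,6-dien-3-olate | C=C[C@](C)([O-])CCC=C(C)C.[K+] | intermediate
4 | 5-bromo-2-{[(3R)-3,7-dimethylocta-1,6-dien-3-yl]oxy}-3-methylbenzaldehyde | C=C[C@](C)(Oc1c(C)cc(Br)cc1C=O)CCC=C(C)C | intermediate
5 | 5-bromo-2-{[(3R)-3,7-dimethylocta-1,6-dien-3-yl]oxy}-1-ethenyl-3-methylbenzene | C=C[C@](C)(Oc1c(C)cc(Br)cc1C=C)CCC=C(C)C | intermediate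
6 | {4-[(3R)-3,7-dimethylocta-1,6-dien-3-yl]oxy-3-ethenyl-5-methylphenyl}lithium | C=C[C@](C)(Oc1c(C)cc([Li])cc1C=C)CCC=C(C)C | intermediate
7 | lithium {4-[(3R)-3,7-dimethylocta-1,6-dien-3-yl]oxy-3-ethenyl-5-methylphenyl}trimethoxyborate | C=C[C@](C)(Oc1c(C)cc([B-](OC)(OC)OC)cc1C=C)CCC=C(C)C.[Li+] | intermediate
8 | 4-{[(3R)-3,7-dimethylocta-1,6-dien-3-yl]oxy}-3-ethenyl-5-methylphenol | C=C[C@](C)(Oc1c(C)cc(O)cc1C=C)CCC=C(C)C | intermediate
9 | {4-[(3R)-3,7-dimethylocta-1,6-dien-3-yl]oxy-3-ethenyl-5-methylphenoxy}tri(propan-2-yl)silane | C=C[C@](C)(Oc1c(C)cc(O[Si](C(C)C)(C(C)C)C(C)C)cc1C=C)CCC=C(C)C | intermediate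
10 | (2E,6R)-6-{2-ethenyl-6-methyl-4-[tri(propan-2-yl)silyloxy]phenoxy}-2,6-dimethylocta-2,7-dien-1-ol | C=C[C@](C)(Oc1c(C)cc(O[Si](C(C)C)(C(C)C)C(C)C)cc1C=C)CC/C=C(\C)CO | intermediate
11 | [4-{[(3R,6E)-8-bromo-3,7-dimethylocta-1,6-dien-3-yl]oxy}-3-ethenyl-5-methylphenoxy]tri(propan-2-yl)silane | C=C[C@](C)(Oc1c(C)cc(O[Si](C(C)C)(C(C)C)C(C)C)cc1C=C)CC/C=C(\C)CBr | intermediate
12 | prop-2-yn-1-ol (propargyl alcohol) | C#CCO | starting material
13 | (5E,9R)-9-{2-ethenyl-6-methyl-4-[tri(propan-2-yl)silyloxy]phenoxy}-5,9-dimethylundeca-5,10-dien-2-yn-1-ol | C=C[C@](C)(Oc1c(C)cc(O[Si](C(C)C)(C(C)C)C(C)C)cc1C=C)CC/C=C(\C)CC#CCO | intermediate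
14 | (2Z,5E,9R)-9-{2-ethenyl-6-methyl-4-[tri(propan-2-yl)silyloxy]phenoxy}-5,9-dimethylundeca-2,5,10-trien-1-ol | C=C[C@](C)(Oc1c(C)cc(O[Si](C(C)C)(C(C)C)C(C)C)cc1C=C)CC/C=C(\C)C/C=C\CO | intermediate
15 | (2Z,5E,9R)-9-{2-ethenyl-6-methyl-4-[tri(propan-2-yl)silyloxy]phenoxy}-5,9-dimethylundeca-2,5,10-trien-1-yl 2,2,2-trichloroethanimidate | C=C[C@](C)(Oc1c(C)cc(O[Si](C(C)C)(C(C)C)C(C)C)cc1C=C)CC/C=C(\C)C/C=C\COC(=N)C(Cl)(Cl)Cl | intermediate
16 | 6-methylhept-5-en-2-one | CC(=O)CCC=C(C)C | starting material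
17 | lithium 6-methylhepta-1,5-dien-2-olate | C=C(O[Li])CCC=C(C)C | intermediate
18 | 6-methylhepta-1,5-dien-2-yl trifluoromethanesulfonate | C=C(CCC=C(C)C)OS(=O)(=O)C(F)(F)F | intermediate
19 | 6-methyl-2-methylidenehept-5-enoic acid | CC(C)=CCCC(=C)C(=O)O | intermediate
20 | (3R,5E,9R)-9-{2-ethenyl-6-methyl-4-[tri(propan-2-yl)silyloxy]phenoxy}-5,9-dimethylundeca-1,5,10-trien-3-yl 6-methyl-2-methylidenehept-5-enoate | CC(C)=CCCC(=C)C(=O)O[C@@H](C=C)C/C(C)=C/CC[C@](C)(C=C)Oc1c(C)cc(O[Si](C(C)C)(C(C)C)C(C)C)cc1C=C | intermediate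
21 | (5R)-5-{(2E)-5-[(2R)-2,8-dimethyl-6-[tri(propan-2-yl)silyloxy]-2H-chromen-2-yl]-2-methylpent-2-en-1-yl}-3-(4-methylpent-3-en-1-yl)furan-2(5H)-one | CC(C)=CCCC1=C[C@@H](C/C(C)=C/CC[C@]2(C)C=Cc3cc(O[Si](C(C)C)(C(C)C)C(C)C)cc(C)c3O2)OC1=O | intermediate
22 | 2'-epi-tuberatolide B, (5R)-5-{(2E)-5-[(2R)-6-hydroxy-2,8-dimethyl-2H-chromen-2-yl]-2-methylpent-2-en-1-yl}-3-(4-methylpent-3-en-1-yl)furan-2(5H)-one | CC(C)=CCCC1=C[C@@H](C/C(C)=C/CC[C@]2(C)C=Cc3cc(O)cc(C)c3O2)OC1=O | target

## Step count and weak points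

Total step count: 12 (steps 1–8, 11 and 12 on the main line; steps 9 and 10 for the acid).
Longest linear sequence: 10 steps (1 → 8, 11, 12).

The three steps most likely to fail:

Step 12 (double ring-closing metathesis). Risks are incomplete closure of the trisubstituted butenolide, or fragmentation through cyclopentene formation at the linalyl vinyl group. The fallback forms the pyran before the lactone precursor is built, sets out from 14 and comes back at 21. Ring-closing metathesis of 14 with the first-generation Grubbs catalyst RuCl2(PCy3)2(=CHPh) in CH2Cl2 at 40 °C, which joins the styrene and vinyl groups but leaves internal alkenes alone, gives the chromene allylic alcohol F8. Cl3CCN and catalytic DBU turn it into the chromene trichloroacetimidate F9. The palladacycle-catalysed esterification of step 11 with 19 gives the chromene ester F10. A single butenolide-forming metathesis with the second-generation Hoveyda–Grubbs catalyst in toluene at 80 °C then gives 21, which is desilylated as in step 12.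

Step 1 (SNAr of a hindered tertiary alkoxide next to an ortho-methyl group). The fallback makes the tertiary C–O bond by π-allylpalladium chemistry, sets out from 2 and comes back at 5. KOH in DMSO/water at 60 °C displaces fluoride from 2 to give 5-bromo-2-hydroxy-3-methylbenzaldehyde F1. Wittig methylenation with 2.2 equiv of Ph3P=CH2 gives 4-bromo-2-ethenyl-6-methylphenol F2. Palladium-catalysed asymmetric allylic etherification of F2 with geranyl methyl carbonate F3 (from geraniol and methyl chloroformate), using Pd2(dba)3·CHCl3 and the DACH-phenyl Trost ligand in CH2Cl2 at rt, gives the branched tertiary ether 5. Here the quaternary centre is set by the ligand instead of by the chiral pool; the ligand antipode is chosen by chiral HPLC comparison with 5 made from 1.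

Step 11 (enantioselective SN2′ esterification on a polyene). The fallback sets the carbinol centre by epoxidation and makes the ester by ordinary acylation, sets out from 13 and comes back at 20. NaAlH2(OCH2CH2OMe)2 in THF at 0 °C reduces 13 to the (2E,5E)-trienol F4. Sharpless asymmetric epoxidation (Ti(OiPr)4, D-(−)-diisopropyl tartrate, t-BuOOH, 4 Å sieves, CH2Cl2, −20 °C) gives the (2R,3R)-epoxy alcohol F5. I2, PPh3 and imidazole give the epoxy iodide F6. Zinc dust in ethanol opens it reductively to the (R)-vinyl carbinol F7, whose C3 keeps the epoxide C–O bond. DCC/DMAP esterification of F7 with 19 gives 20.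

## Further compounds

F1 | step 1 | 5-bromo-2-hydroxy-3-methylbenzaldehyde | O=Cc1cc(Br)cc(C)c1O
F2 | step 1 | 4-bromo-2-ethenyl-6-methylphenol | C=Cc1cc(Br)cc(C)c1O
F3 | step 1 | (2E)-3,7-dimethylocta-2,6-dien-1-yl methyl carbonate (geranyl methyl carbonate) | COC(=O)OC/C=C(\C)CCC=C(C)C
F4 | step 11 | (2E,5E,9R)-9-{2-ethenyl-6-methyl-4-[tri(propan-2-yl)silyloxy]phenoxy}-5,9-dimethylundeca-2,5,10-trien-1-ol | C=C[C@](C)(Oc1c(C)cc(O[Si](C(C)C)(C(C)C)C(C)C)cc1C=C)CC/C=C(\C)C/C=C/CO
F5 | step 11 | [(2R,3R)-3-{(2E,6R)-6-{2-ethenyl-6-methyl-4-[tri(propan-2-yl)silyloxy]phenoxy}-2,6-dimethylocta-2,7-dien-1-yl}oxiran-2-yl]methanol | OC[C@H]1O[C@@H]1C/C(C)=C/CC[C@](C)(C=C)Oc1c(C)cc(O[Si](C(C)C)(C(C)C)C(C)C)cc1C=C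
F6 | step 11 | (2S,3R)-2-(iodomethyl)-3-{(2E,6R)-6-{2-ethenyl-6-methyl-4-[tri(propan-2-yl)silyloxy]phenoxy}-2,6-dimethylocta-2,7-dien-1-yl}oxirane | IC[C@H]1O[C@@H]1C/C(C)=C/CC[C@](C)(C=C)Oc1c(C)cc(O[Si](C(C)C)(C(C)C)C(C)C)cc1C=C
F7 | step 11 | (3R,5E,9R)-9-{2-ethenyl-6-methyl-4-[tri(propan-2-yl)silyloxy]phenoxy}-5,9-dimethylundeca-1,5,10-trien-3-ol | C=C[C@H](O)C/C(C)=C/CC[C@](C)(C=C)Oc1c(C)cc(O[Si](C(C)C)(C(C)C)C(C)C)cc1C=C
F8 | step 12 | (2Z,5E)-8-{(2R)-2,8-dimethyl-6-[tri(propan-2-yl)silyloxy]-2H-chromen-2-yl}-5-methylocta-2,5-dien-1-ol | C[C@@]1(CC/C=C(\C)C/C=C\CO)C=Cc2cc(O[Si](C(C)C)(C(C)C)C(C)C)cc(C)c2O1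
F9 | step 12 | (2Z,5E)-8-{(2R)-2,8-dimethyl-6-[tri(propan-2-yl)silyloxy]-2H-chromen-2-yl}-5-methylocta-2,5-dien-1-yl 2,2,2-trichloroethanimidate | C[C@@]1(CC/C=C(\C)C/C=C\COC(=N)C(Cl)(Cl)Cl)C=Cc2cc(O[Si](C(C)C)(C(C)C)C(C)C)cc(C)c2O1
F10 | step 12 | (3R,5E)-8-{(2R)-2,8-dimethyl-6-[tri(propan-2-yl)silyloxy]-2H-chromen-2-yl}-5-methylocta-1,5-dien-3-yl 6-methyl-2-methylidenehept-5-enoate | CC(C)=CCCC(=C)C(=O)O[C@@H](C=C)C/C(C)=C/CC[C@]1(C)C=Cc2cc(O[Si](C(C)C)(C(C)C)C(C)C)cc(C)c2O1
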